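The easy step comes first. In the eta run, X and D turn Q into E while L reads 50.0% at the start and 51.0% at the end, so I take L as standing still. An excess of 90% then asks for Q at 5.26% of L, which is 4.25 halvings of Q.

- eta: Q 20 mM; L 20 mM; D 1.2 equiv; X 16 mol%; run made earlier
- flask: Q 20 mM; D 1.20 equiv; X 11 mol%; L 20 mM; time 10 min

eta run (percent of the Q and L together charged)

| time / s | L / % | Q / % | E / % |
|---|---|---|---|
| 10.0 | 50.0 | 48.7 | 0.8 |
| 20.0 | 50.5 | 47.2 | 2.7 |
| 40.0 | 50.1 | 42.3 | 7.7 |
| 60.0 | 51.0 | 36.7 | 13.3 |

(readings scatter by 0.5 percentage points)

- whether the excess of L over Q among what is left of the two reaches 90% by 10 min (no / yes)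
- the highest excess of L over Q among what is left of the two up to 10 min

- X is single-handed; Q and L are mirror images of each other, charged as a racemate, each of them at the stated concentration
- D is a solid; its amount is given per volume of the solution
- at the start none of D is in solution
- no earlier run changes the charge of X; that part of a forecast is a guess

How fast does Q halve? I read the pace k, the fraction of Q lost per second (a pseudo-first-order constant), in two ways over the last interval of the eta run. The fall of Q gives 0.00710 s⁻¹. The gain of E over the mean Q gives 0.00709 s⁻¹. These are different readings and they agree, so I trust the value. Between the first two readings the ways part, at 0.00313 s⁻¹ and 0.00396 s⁻¹. But Q drops there by 1.5 percentage points with a scatter of 0.5 points, so the gap tells me nothing.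

Scaling k with X, which is a guess, gives 2.37 min, my estimate of the half-life of Q at this flask's loading. The halvings then take 10.1 min, about the 10 min allowed. Yet the pace was still rising in the eta run, from 0.00548 s⁻¹ one interval earlier. So I commit to yes, with the excess passing 90% before the time is up.

The forecast says yes with a top of 97%, and warns: “Catalyst death or limited D are the main risks”. The flask gives yes and a top of 98.8%.

    J + X + Q → X + E (k = 1000 L² mol⁻² s⁻¹)
    D ⇌ J, rate k2*(cs2 - [J]) while solid is left; crystals form when [J] > cs2 (solubility = 10.0 mM, k = 0.0150 s⁻¹)
    J → Z (k = 4.40 × 10⁻⁵ s⁻¹)
    J + X + L → X + G (k = 7.70 L² mol⁻² s⁻¹)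

In this flask Q's half-life by its step with J and X at 10.0 min is 1.6 min, shorter than the 2.37 min I carried, and the excess reaches 90% at 5.54 min, earlier than my 10.1 min. L's half-life by its step with J and X at 1.76 min is 3.4 h, long against the 10 min, while Q's at 10.0 min is short against it, and at 10.0 min the flask holds 0.59% of the Q charged and 96% of the L charged.

(The numbers in the tables stem from a simulated flask from invented constants.)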